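The target is epicatechin-(4β→6)-catechin-(4α→6)-catechin. The top unit comes from (−)-epicatechin; both catechin units come from one benzylated monomer whose ring C is built de novo. The disconnection reads O1–C2(aryl)–C3 of ring C of the middle catechin as the ambident enolate of 3',4'-bis(benzyloxy)acetophenone and C4/C8a of ring A as a 1,3-dielectrophile, a 2-bromobenzyl bromide. One flask joins them: C-benzylation makes C3–C4, copper-catalysed enolate O-arylation makes O1–C8a, and a flat 4H-chromene (flav-2-ene) results. Reagent-controlled hydroboration then writes the 2,3-trans stereochemistry onto the flat ring, and two C8-bromide-directed C4→C6 Friedel–Crafts couplings assemble the trimer.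

Key step: step 5

Remark: flavan numbering (O1, C2, C3, C4, C4a, C5 to C8, C8a) is used for every unit; 1, 7 and 15 are taken as catalogue compounds, and the sense of induction in step 6 is assigned by analogy with 1-arylcycloalkenes (the antipodal reagent from (−)-α-pinene is equally available).

**Route**

Step 1
Reactants: 1 5-bromoresorcinol
Product: 2 1,3-bis(benzyloxy)-5-bromobenzene
Conditions: BnBr (2.2 equiv), K2CO3, DMF, 60 °C
Reagents that add atoms: benzyl bromide, BrCc1ccccc1
Why: Williamson etherification of both phenols; the aryl bromide is inert to carbonate base.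

Step 2
Reactants: 2 1,3-bis(benzyloxy)-5-bromobenzene
Product: 4 2,4-bis(benzyloxy)-6-bromobenzaldehyde, via aryl iminium chloride 3 (not isolated)
Conditions: POCl3, DMF, 0 → 70 °C; then aq. NaOAc, rt
Reagents that add atoms: N,N-dimethylformamide, CN(C)C=O; water, O
Why: Vilsmeier–Haack formylation should go para to one benzyloxy group and ortho to the other, next to bromine, as it does with 1-bromo-3,5-dimethoxybenzene, which places the future C4 between the bromide (future C8a) and an ether (future C5).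

Step 3
Reactants: 4 2,4-bis(benzyloxy)-6-bromobenzaldehyde
Product: 5 [2,4-bis(benzyloxy)-6-bromophenyl]methanol
Conditions: NaBH4, THF/MeOH, 0 °C
Reagents that add atoms: none
Why: Borohydride reduction of the aldehyde leaves the aryl bromide and the benzyl ethers untouched.

Step 4
Reactants: 5 [2,4-bis(benzyloxy)-6-bromophenyl]methanol
Product: 6 1,5-bis(benzyloxy)-3-bromo-2-(bromomethyl)benzene
Conditions: PBr3, CH2Cl2, 0 °C; used without storage
Reagents that add atoms: phosphorus tribromide, BrP(Br)Br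
Why: Standard conversion of an electron-rich benzylic alcohol into its bromide; the product is reactive and should be taken on at once.

Step 5
Reactants: 7 3',4'-bis(benzyloxy)acetophenone (1.5 equiv); 6 1,5-bis(benzyloxy)-3-bromo-2-(bromomethyl)benzene
Product: 9 5,7-bis(benzyloxy)-2-[3,4-bis(benzyloxy)phenyl]-4H-chromene, via C-benzylated ketone 8 (not isolated)
Conditions: LiN(SiMe3)2, THF, −78 °C; add 6, −78 → 0 °C; then, in the same flask, CuI (10 mol %), 1,10-phenanthroline (20 mol %), Cs2CO3, DMF, 100 °C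
Reagents that add atoms: none
Why: Proposed new method: the lithium enolate of 7 is benzylated on carbon by 6 (SN2 at the benzylic bromide, forming C3–C4) to give ketone 8, whose enolate, regenerated by Cs2CO3, should undergo copper-catalysed intramolecular Ullmann-type O-arylation (oxidative addition of the aryl bromide to a monovalent copper enolate, then C–O reductive elimination, forming O1–C8a). The closest known reaction type is the CuI-catalysed domino C-benzylation/O-arylation of β-keto esters with 2-bromobenzyl bromides to 4H-chromenes, together with copper-catalysed intramolecular O-arylation of simple ketone enolates to benzofurans; the extension is the use of a non-stabilised aryl methyl ketone enolate. Ring C closes as a six-membered ring through the enolate oxygen (6-exo with respect to the C8a–Br bond), the (Z)-enolate preferred for aryl ketones holding O1 and C4 cis, while C-arylation would need a four-membered ring. No stereocentre is formed: the product is the flat enol ether, and C2 and C3 are set in step 6. The step needs C- over O-benzylation and mono- over dialkylation, which the lithium enolate in THF at low temperature and the excess of 7 should secure, and it needs the aryl bromide to survive the first stage, which it should in the absence of copper.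

Step 6
Reactants: 9 5,7-bis(benzyloxy)-2-[3,4-bis(benzyloxy)phenyl]-4H-chromene
Product: 11 5,7,3',4'-tetra-O-benzyl-(+)-catechin, via flavanyl isopinocampheylborane 10 (not isolated)
Conditions: IpcBH2 (from (+)-α-pinene), THF, −25 °C; then NaOH, H2O2, 0 °C → rt
Reagents that add atoms: hydrogen peroxide, OO
Why: Asymmetric hydroboration–oxidation: IpcBH2 adds syn across the trisubstituted enol ether with boron at C3 (β to O1, distal to the aryl group) and oxidation with retention gives the 2,3-trans alcohol, the face being chosen by the isopinocampheyl group, since the reagent from (+)-α-pinene converts 1-arylcycloalkenes into (1S,2R)-trans-2-arylcycloalkanols, the spatial equivalent of (2R,3S) here.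

Step 7
Reactants: 11 5,7,3',4'-tetra-O-benzyl-(+)-catechin
Product: 12 8-bromo-5,7,3',4'-tetra-O-benzyl-(+)-catechin
Conditions: NBS (1.0 equiv), CH2Cl2, −78 °C → rt
Reagents that add atoms: N-bromosuccinimide, O=C1CCC(=O)N1Br
Why: Electrophilic aromatic bromination goes to C8, the most nucleophilic position of ring A, and blocks it so that later Friedel–Crafts attack must use C6; 12 serves both as the precursor of the middle unit (step 8) and, in excess, as the lower unit (step 9).

Step 8
Reactants: 12 8-bromo-5,7,3',4'-tetra-O-benzyl-(+)-catechin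
Product: 13 8-bromo-5,7,3',4'-tetra-O-benzyl-4β-(2-hydroxyethoxy)-(+)-catechin
Conditions: DDQ (2 equiv), ethylene glycol (6 equiv), CH2Cl2, rt
Reagents that add atoms: ethylene glycol, OCCO
Why: DDQ abstracts hydride from C4 (benzylic oxidation through the ring A-stabilised cation) and the glycol traps it, expected trans to the C2 aryl group; the C4 configuration is erased in step 9.

Step 9
Reactants: 13 8-bromo-5,7,3',4'-tetra-O-benzyl-4β-(2-hydroxyethoxy)-(+)-catechin; 12 8-bromo-5,7,3',4'-tetra-O-benzyl-(+)-catechin (4 equiv, excess recovered and recycled)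
Product: 14 8,8'-dibromo-octa-O-benzyl-catechin-(4α→6)-catechin
Conditions: TiCl4 (2 equiv), CH2Cl2/THF 9:1, 0 °C → rt; aq. NaHCO3
Reagents that add atoms: none
Why: Friedel–Crafts interflavan coupling: TiCl4 ionises the C4 ether of 13 and C6 of 12 (C8 is brominated) attacks the cation anti to the C3 hydroxyl, which should give the 3,4-trans (4α) linkage typical of the 2,3-trans series, while the excess of 12 suppresses self-condensation of 13.

Step 10
Reactants: 15 (−)-epicatechin
Product: 16 5,7,3',4'-tetra-O-benzyl-(−)-epicatechin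
Conditions: BnBr (4.2 equiv), K2CO3, DMF, 0 °C → rt
Reagents that add atoms: benzyl bromide, BrCc1ccccc1
Why: Williamson etherification of the four phenols in preference to the far less acidic C3 alcohol.

Step 11
Reactants: 16 5,7,3',4'-tetra-O-benzyl-(−)-epicatechin
Product: 17 5,7,3',4'-tetra-O-benzyl-4β-(2-hydroxyethoxy)-(−)-epicatechin
Conditions: DDQ (2 equiv), ethylene glycol (6 equiv), CH2Cl2, rt
Reagents that add atoms: ethylene glycol, OCCO
Why: DDQ benzylic oxidation at C4 with capture of the cation by the glycol from the β face, anti to the C2 aryl and C3 hydroxyl groups.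

Step 12
Reactants: 17 5,7,3',4'-tetra-O-benzyl-4β-(2-hydroxyethoxy)-(−)-epicatechin
Product: 18 6,8-dibromo-5,7,3',4'-tetra-O-benzyl-4β-(2-hydroxyethoxy)-(−)-epicatechin
Conditions: NBS (2.1 equiv), CH2Cl2, −40 °C → rt
Reagents that add atoms: N-bromosuccinimide, O=C1CCC(=O)N1Br
Why: Two-fold electrophilic bromination at C8 and C6 removes every nucleophilic position of ring A, so this unit can act only as an electrophile.

Step 13
Reactants: 18 6,8-dibromo-5,7,3',4'-tetra-O-benzyl-4β-(2-hydroxyethoxy)-(−)-epicatechin (1.5 equiv); 14 8,8'-dibromo-octa-O-benzyl-catechin-(4α→6)-catechin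
Product: 19 tetrabromo-dodeca-O-benzyl-epicatechin-(4β→6)-catechin-(4α→6)-catechin
Conditions: TiCl4 (2 equiv), CH2Cl2/THF 9:1, 0 °C → rt; aq. NaHCO3
Reagents that add atoms: none
Why: Same Friedel–Crafts coupling: the cation from 18 is attacked by C6 of the upper unit of 14, the only free ring A position, from the β face anti to both the C2 aryl and the C3 hydroxyl groups, which should give the 4β linkage.

Step 14
Reactants: 19 tetrabromo-dodeca-O-benzyl-epicatechin-(4β→6)-catechin-(4α→6)-catechin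
Product: 20 epicatechin-(4β→6)-catechin-(4α→6)-catechin (CNP0163146.4)
Conditions: H2 (1 atm), Pd(OH)2/C, Et3N, THF/MeOH/H2O, rt
Reagents that add atoms: none
Why: Hydrogenolysis should cleave the twelve benzyl ethers and the four aryl C–Br bonds in one operation, Et3N taking up HBr so that the acid-labile interflavan bonds survive.

**Compound list**

1 | 5-bromoresorcinol | Oc1cc(O)cc(Br)c1 | starting material
2 | 1,3-bis(benzyloxy)-5-bromobenzene | Brc1cc(OCc2ccccc2)cc(OCc2ccccc2)c1 | intermediate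
3 | [2,4-bis(benzyloxy)-6-bromophenyl]methylidene-dimethyliminium chloride | C[N+](C)=Cc1c(Br)cc(OCc2ccccc2)cc1OCc1ccccc1.[Cl-] | intermediate
4 | 2,4-bis(benzyloxy)-6-bromobenzaldehyde | O=Cc1c(Br)cc(OCc2ccccc2)cc1OCc1ccccc1 | intermediate
5 | [2,4-bis(benzyloxy)-6-bromophenyl]methanol | OCc1c(Br)cc(OCc2ccccc2)cc1OCc1ccccc1 | intermediate
6 | 1,5-bis(benzyloxy)-3-bromo-2-(bromomethyl)benzene | BrCc1c(Br)cc(OCc2ccccc2)cc1OCc1ccccc1 | intermediate
7 | 1-[3,4-bis(benzyloxy)phenyl]ethanone (3',4'-bis(benzyloxy)acetophenone) | CC(=O)c1ccc(OCc2ccccc2)c(OCc2ccccc2)c1 | starting material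
8 | 3-[2,4-bis(benzyloxy)-6-bromophenyl]-1-[3,4-bis(benzyloxy)phenyl]propan-1-one | O=C(CCc1c(Br)cc(OCc2ccccc2)cc1OCc1ccccc1)c1ccc(OCc2ccccc2)c(OCc2ccccc2)c1 | intermediate
9 | 5,7-bis(benzyloxy)-2-[3,4-bis(benzyloxy)phenyl]-4H-chromene (5,7,3',4'-tetrakis(benzyloxy)flav-2-ene) | C1(c2ccc(OCc3ccccc3)c(OCc3ccccc3)c2)=CCc2c(OCc3ccccc3)cc(OCc3ccccc3)cc2O1 | intermediate
10 | (2,3-trans-tetra-O-benzylflavan-3-yl)(isopinocampheyl)borane, boron on C3 trans to the C2 aryl group, same spatial arrangement at C2 and C3 as 11 | C[C@H]1[C@H](B[C@H]3Cc4c(OCc5ccccc5)cc(OCc5ccccc5)cc4O[C@@H]3c6ccc(OCc5ccccc5)c(OCc5ccccc5)c6)C[C@@H]2C[C@H]1C2(C)C | intermediate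
11 | (2R,3S)-5,7-bis(benzyloxy)-2-[3,4-bis(benzyloxy)phenyl]chroman-3-ol (5,7,3',4'-tetra-O-benzyl-(+)-catechin) | O(Cc1ccccc1)c1cc(OCc2ccccc2)c2c(c1)O[C@H](c1ccc(OCc3ccccc3)c(OCc3ccccc3)c1)[C@@H](O)C2 | intermediate
12 | (2R,3S)-8-bromo-5,7,3',4'-tetra-O-benzylcatechin | O(Cc1ccccc1)c1cc(OCc2ccccc2)c2c(c1Br)O[C@H](c1ccc(OCc3ccccc3)c(OCc3ccccc3)c1)[C@@H](O)C2 | intermediate
13 | (2R,3S,4S)-8-bromo-5,7,3',4'-tetra-O-benzyl-4-(2-hydroxyethoxy)catechin (4β ether) | O(Cc1ccccc1)c1cc(OCc2ccccc2)c2c(c1Br)O[C@H](c1ccc(OCc3ccccc3)c(OCc3ccccc3)c1)[C@@H](O)[C@H]2OCCO | intermediate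
14 | 8,8'-dibromo-octa-O-benzyl-catechin-(4α→6)-catechin (upper unit 2,3-trans-3,4-trans, C6 free; lower unit linked through C6) | c1c(OCc5ccccc5)c(Br)c2c(c1OCc5ccccc5)[C@@H](c3c(OCc5ccccc5)c(Br)c4c(c3OCc5ccccc5)C[C@H](O)[C@@H](c6ccc(OCc5ccccc5)c(OCc5ccccc5)c6)O4)[C@H](O)[C@@H](c6ccc(OCc5ccccc5)c(OCc5ccccc5)c6)O2 | intermediate
15 | (−)-epicatechin, (2R,3R) | Oc1cc(O)c2c(c1)O[C@H](c1ccc(O)c(O)c1)[C@H](O)C2 | starting material
16 | (2R,3R)-5,7,3',4'-tetra-O-benzylepicatechin | O(Cc1ccccc1)c1cc(OCc2ccccc2)c2c(c1)O[C@H](c1ccc(OCc3ccccc3)c(OCc3ccccc3)c1)[C@H](O)C2 | intermediate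
17 | (2R,3R,4S)-5,7,3',4'-tetra-O-benzyl-4-(2-hydroxyethoxy)epicatechin (4β ether) | O(Cc1ccccc1)c1cc(OCc2ccccc2)c2c(c1)O[C@H](c1ccc(OCc3ccccc3)c(OCc3ccccc3)c1)[C@H](O)[C@H]2OCCO | intermediate
18 | (2R,3R,4S)-6,8-dibromo-5,7,3',4'-tetra-O-benzyl-4-(2-hydroxyethoxy)epicatechin | O(Cc1ccccc1)c1c(Br)c(OCc2ccccc2)c2c(c1Br)O[C@H](c1ccc(OCc3ccccc3)c(OCc3ccccc3)c1)[C@H](O)[C@H]2OCCO | intermediate
19 | dodeca-O-benzyl-epicatechin-(4β→6)-catechin-(4α→6)-catechin with Br at C6 and C8 of the top unit and at C8 of the middle and bottom units | O(Cc5ccccc5)c1c(Br)c(OCc5ccccc5)c2c(c1Br)O[C@H](c6ccc(OCc5ccccc5)c(OCc5ccccc5)c6)[C@H](O)[C@H]2c1c(OCc5ccccc5)c(Br)c2c(c1OCc5ccccc5)[C@@H](c3c(OCc5ccccc5)c(Br)c4c(c3OCc5ccccc5)C[C@H](O)[C@@H](c6ccc(OCc5ccccc5)c(OCc5ccccc5)c6)O4)[C@H](O)[C@@H](c6ccc(OCc5ccccc5)c(OCc5ccccc5)c6)O2 | intermediate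
20 | epicatechin-(4β→6)-catechin-(4α→6)-catechin (CNP0163146.4) | Oc1cc(O)c2c(c1)O[C@H](c1ccc(O)c(O)c1)[C@H](O)[C@H]2c1c(O)cc2c(c1O)[C@@H](c1c(O)cc3c(c1O)C[C@H](O)[C@@H](c1ccc(O)c(O)c1)O3)[C@H](O)[C@@H](c1ccc(O)c(O)c1)O2 | target

**Step count and risks**

Total steps: 14. Longest linear sequence: 11 steps (steps 1, 2, 3, 4, 5, 6, 7, 8, 9, 13, 14).

The three steps most likely to fail:

Step 5. The enolate of the methyl ketone may be alkylated twice, and the copper cycle may stall on the weakly acidic, electron-rich ketone so that protodebromination overtakes ring closure. The fallback sets out from 7 and 6 and comes back at 9. Ketone 7 is acylated with diallyl carbonate (NaH, THF, reflux) to allyl 3-[3,4-bis(benzyloxy)phenyl]-3-oxopropanoate F1. F1 and 6 then undergo the known domino of this substrate class (CuI, 1,10-phenanthroline, Cs2CO3, DMF, 100 °C), which still forms C3–C4 and O1–C8a in one flask, through the C-benzylated keto ester F2 (not isolated), to give allyl 5,7-bis(benzyloxy)-2-[3,4-bis(benzyloxy)phenyl]-4H-chromene-3-carboxylate F3. Deallylation (Pd(PPh3)4, morpholine, THF) gives the 4H-chromene-3-carboxylic acid F4, which should lose CO2 on warming in DMSO (protonation at C3, then loss of CO2 from the 2-aryl oxocarbenium) to return 9.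

Step 6. Enantiofacial discrimination by the chiral borane may be poor on the cyclic aryl enol ether, or its sense may be opposite to the analogy. The fallback sets out from 9 and comes back at 11. Hydroboration with BH3·THF and oxidation (NaOH, H2O2) should give the racemic 2,3-trans-tetra-O-benzylflavan-3-ol F5. Esterification with (S)-O-methylmandelic acid (DCC, DMAP, CH2Cl2) gives the ester of the (2R,3S) alcohol F6 and the ester of the (2S,3R) alcohol F7, which are separated by chromatography or crystallisation. Saponification of F6 (LiOH, THF/H2O) returns 11.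

Step 13. Attack of the hindered C6 of the dimer on a cation carrying two bromines may be slow, so that alkylation of a ring B or acid cleavage of the existing interflavan bond consumes the advanced dimer. The fallback reverses the order of assembly; it sets out from 13, 18 and 12 and comes back at 19. Compound 13 is converted (4-methylbenzenethiol, BF3·OEt2, CH2Cl2, −78 °C) into 8-bromo-tetra-O-benzyl-4-(4-methylphenylthio)catechin F8, whose thioether tolerates hard Lewis acids. F8, used in excess as the C6 nucleophile, is coupled with 18 (BF3·OEt2, CH2Cl2, −30 °C) to the epicatechin-(4β→6)-catechin 4-thioether F9. Thiophilic activation of F9 (AgBF4, THF, 0 °C) in the presence of excess 12 then forms the 4α→6 bond and gives 19. Both couplings then use a monomeric nucleophile in excess.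

**Further compounds**

F1 | step 5 | allyl 3-[3,4-bis(benzyloxy)phenyl]-3-oxopropanoate | C=CCOC(=O)CC(=O)c1ccc(OCc2ccccc2)c(OCc2ccccc2)c1
F2 | step 5 | allyl 2-[2,4-bis(benzyloxy)-6-bromobenzyl]-3-[3,4-bis(benzyloxy)phenyl]-3-oxopropanoate (not isolated) | C=CCOC(=O)C(Cc1c(Br)cc(OCc2ccccc2)cc1OCc1ccccc1)C(=O)c1ccc(OCc2ccccc2)c(OCc2ccccc2)c1
F3 | step 5 | allyl 5,7-bis(benzyloxy)-2-[3,4-bis(benzyloxy)phenyl]-4H-chromene-3-carboxylate | C=CCOC(=O)C1=C(c2ccc(OCc3ccccc3)c(OCc3ccccc3)c2)Oc2cc(OCc3ccccc3)cc(OCc3ccccc3)c2C1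
F4 | step 5 | 5,7-bis(benzyloxy)-2-[3,4-bis(benzyloxy)phenyl]-4H-chromene-3-carboxylic acid | OC(=O)C1=C(c2ccc(OCc3ccccc3)c(OCc3ccccc3)c2)Oc2cc(OCc3ccccc3)cc(OCc3ccccc3)c2C1
F5 | step 6 | racemic 2,3-trans-5,7,3',4'-tetra-O-benzylflavan-3-ol (both enantiomers) | O(Cc1ccccc1)c1cc(OCc2ccccc2)c2c(c1)O[C@H](c1ccc(OCc3ccccc3)c(OCc3ccccc3)c1)[C@@H](O)C2.O(Cc1ccccc1)c1cc(OCc2ccccc2)c2c(c1)O[C@@H](c1ccc(OCc3ccccc3)c(OCc3ccccc3)c1)[C@H](O)C2
F6 | step 6 | (S)-O-methylmandelate of (2R,3S)-5,7,3',4'-tetra-O-benzylcatechin | O(Cc1ccccc1)c1cc(OCc2ccccc2)c2c(c1)O[C@H](c1ccc(OCc3ccccc3)c(OCc3ccccc3)c1)[C@@H](OC(=O)[C@@H](OC)c1ccccc1)C2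
F7 | step 6 | (S)-O-methylmandelate of the (2S,3R) enantiomer | O(Cc1ccccc1)c1cc(OCc2ccccc2)c2c(c1)O[C@@H](c1ccc(OCc3ccccc3)c(OCc3ccccc3)c1)[C@H](OC(=O)[C@@H](OC)c1ccccc1)C2
F8 | step 13 | 8-bromo-5,7,3',4'-tetra-O-benzyl-4-(4-methylphenylthio)catechin (3,4-trans epimer drawn; either epimer serves) | O(Cc1ccccc1)c1cc(OCc2ccccc2)c2c(c1Br)O[C@H](c1ccc(OCc3ccccc3)c(OCc3ccccc3)c1)[C@@H](O)[C@@H]2Sc1ccc(C)cc1
F9 | step 13 | 6,8-dibromo-tetra-O-benzylepicatechin-(4β→6)-[8-bromo-tetra-O-benzyl-4-(4-methylphenylthio)catechin] | O(Cc5ccccc5)c1c(Br)c(OCc5ccccc5)c2c(c1Br)O[C@H](c6ccc(OCc5ccccc5)c(OCc5ccccc5)c6)[C@H](O)[C@H]2c1c(OCc5ccccc5)c(Br)c2c(c1OCc5ccccc5)[C@@H](Sc3ccc(C)cc3)[C@H](O)[C@@H](c6ccc(OCc5ccccc5)c(OCc5ccccc5)c6)O2
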